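**Retrosynthetic overview**
1. Kanzonol E ⇒ one last operation (one-carbon expansion of a furan ring to the dimethylpyran ring, THP loss, γ-pyrone C–O closure) ⇒ 1-(benzofuran-5-yl)-3-aryl-1,3-diketone + an isopropenyl nucleophile.
2. Enabling feature: in the pyran ring O–CMe2–CH=CH–C3'–C4', the five atoms other than CMe2 are exactly the furan ring of a benzofuran (O1, C2, C3, C3a, C7a), with the cis C=C already in place. The enol-ether C2–O1 bond is the ether bond that Ni(0) cleaves, and the freed phenol O–H then lies 1,7 to the end of the new diene.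
3. Diketone ⇒ crossed Claisen condensation of methyl benzofuran-5-carboxylate with 2-hydroxy-5-prenyl-4-(THP-oxy)acetophenone. The latter ⇒ α-selective Suzuki–Miyaura prenylation of the mono-THP ether of 5-bromo-2,4-dihydroxyacetophenone.
4. Ring order: both benzene rings and the furan ring are bought. In step 4 the furan ring is first expanded to the pyran ring (5 → 6), then the γ-pyrone ring closes.

Key step: step 4

Remark on the chemistry: Kanzonol E has no stereocentre and no stereogenic axis, so it is achiral. Its only stereo-element is the ring-locked cis C=C of the pyran ring. The THP-bearing intermediates are racemic at the acetal carbon, which is their only stereocentre and is lost in step 4. The 1,3-diketones are drawn as diketo tautomers.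

Step 1
Reactants: 1 1-(5-bromo-2,4-dihydroxyphenyl)ethan-1-one
Product: 2 1-[5-bromo-2-hydroxy-4-(tetrahydro-2H-pyran-2-yloxy)phenyl]ethan-1-one (racemic)
Conditions: DHP, PPTS (cat.), CH2Cl2, rt
Reagents that add atoms: 3,4-dihydro-2H-pyran, C1=COCCC1
Why: Acid-catalysed addition of a phenol to an enol ether (THP acetal formation) should take only the 4-OH, because the 2-OH is held in the hydrogen bond to the acetyl C=O; the acetal carbon forms racemic and is removed later.

Step 2
Reactants: 2 1-[5-bromo-2-hydroxy-4-(tetrahydro-2H-pyran-2-yloxy)phenyl]ethan-1-one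
Product: 3 1-[2-hydroxy-5-(3-methylbut-2-en-1-yl)-4-(tetrahydro-2H-pyran-2-yloxy)phenyl]ethan-1-one (racemic)
Conditions: prenylBpin, Pd-PEPPSI-IPent (cat.), aq KOH, THF, 70 °C
Reagents that add atoms: 3-methylbut-2-en-1-ylboronic acid pinacol ester, CC(C)=CCB1OC(C)(C)C(C)(C)O1
Why: Suzuki–Miyaura coupling of an aryl bromide with a 3,3-disubstituted allylboronate, for which bulky Pd–NHC catalysts are known to give the α (linear, prenyl) product, and the bromine fixes the ring position while the THP acetal and ketone tolerate the base.

Step 3
Reactants: 3 1-[2-hydroxy-5-(3-methylbut-2-en-1-yl)-4-(tetrahydro-2H-pyran-2-yloxy)phenyl]ethan-1-one; 4 methyl 1-benzofuran-5-carboxylate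
Product: 5 1-(1-benzofuran-5-yl)-3-[2-hydroxy-5-(3-methylbut-2-en-1-yl)-4-(tetrahydro-2H-pyran-2-yloxy)phenyl]propane-1,3-dione (racemic)
Conditions: NaH, THF, reflux; AcOH quench
Reagents that add atoms: none
Why: Crossed Claisen condensation of the phenoxide–enolate dianion of an o-hydroxyacetophenone with a non-enolisable aryl ester, driven by formation of the diketonate, is the classical direct entry to o-hydroxydibenzoylmethanes.

Step 4
Reactants: 5 1-(1-benzofuran-5-yl)-3-[2-hydroxy-5-(3-methylbut-2-en-1-yl)-4-(tetrahydro-2H-pyran-2-yloxy)phenyl]propane-1,3-dione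
Product: 10 Kanzonol E, via (Z)-dienylphenol diketone 6 (not isolated), via o-quinone methide 7 (not isolated), via chromene diketone THP ether 8 (not isolated), via chromene diketone 9 (not isolated)
Conditions: (i) isopropenylMgBr (4.5 equiv), Ni(cod)2/PCy3 (cat.), THF–toluene, 0 to 40 °C; (ii) AcOH containing 10 % H2O, THF distilled off, 100 °C
Reagents that add atoms: isopropenylmagnesium bromide, CC(=C)[Mg]Br
Why: Proposed new method: the first two equivalents of Grignard reagent turn the phenol and the 1,3-diketone of 5 into a magnesium chelate that resists addition, Ni(0) then inserts into the enol-ether C2–O1 bond of the benzofuran, and transmetalation and reductive elimination with retention place the isopropenyl group on C2, so the furan ring is cut open to the (Z)-dienyl phenoxide (6 after the AcOH quench). On warming, a [1,7]-H shift from the phenol O–H to the diene CH2 terminus gives o-quinone methide 7, whose oxa-6π electrocyclisation makes the O–CMe2 bond (8), so the five furan atoms O1, C2, C3, C3a and C7a all reappear in the six-membered pyran, which has grown by the one carbon inserted between O1 and C2. The closest known reaction types are the nickel-catalysed Kumada-type ring-opening coupling of benzofurans with aryl and methyl Grignard reagents, the reductive lithiation/ketone addition/acid closure that turns benzofuran into 2H-chromenes, and the thermal cyclisation of (Z)-o-butadienylphenols; new are the alkenyl Grignard partner, the diketonate-bearing substrate and the telescoping into a one-carbon ring expansion. Ring closures: the pyran closes by thermal disrotatory 6π electrocyclisation of the oxatriene, and the γ-pyrone closes by 6-exo-trig addition of the 2-OH to the aroyl C=O of 9 followed by loss of water, after the aryl THP acetal of 8 has been hydrolysed in the same aqueous acetic acid. No stereocentre is formed, and the only stereo-element, the cis C=C of the pyran, is inherited from the benzofuran ring and is ring-locked again in the product. The step needs Ni to choose the furan C2–O1 bond over the aryl–O(THP) and aryl–OMg bonds, which is secured because a benzofuran C(sp2)–O bond is the most reactive ether bond towards Ni(0) while the competing bonds sit on an electron-rich anionic arene, and it needs the o-prenylphenol to survive, which is why only acetic acid buffered by the magnesium acetate formed in the quench is used and no strong acid.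

**Compound list**
1 | 1-(5-bromo-2,4-dihydroxyphenyl)ethan-1-one | CC(=O)c1cc(Br)c(O)cc1O | starting material
2 | 1-[5-bromo-2-hydroxy-4-(tetrahydro-2H-pyran-2-yloxy)phenyl]ethan-1-one (racemic) | CC(=O)c1cc(Br)c(OC2CCCCO2)cc1O | intermediate
3 | 1-[2-hydroxy-5-(3-methylbut-2-en-1-yl)-4-(tetrahydro-2H-pyran-2-yloxy)phenyl]ethan-1-one (racemic) | CC(=O)c1cc(CC=C(C)C)c(OC2CCCCO2)cc1O | intermediate
4 | methyl 1-benzofuran-5-carboxylate | COC(=O)c1ccc2occc2c1 | starting material
5 | 1-(1-benzofuran-5-yl)-3-[2-hydroxy-5-(3-methylbut-2-en-1-yl)-4-(tetrahydro-2H-pyran-2-yloxy)phenyl]propane-1,3-dione (racemic) | CC(C)=CCc1cc(C(=O)CC(=O)c2ccc3occc3c2)c(O)cc1OC4CCCCO4 | intermediate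
6 | 1-{4-hydroxy-3-[(1Z)-3-methylbuta-1,3-dien-1-yl]phenyl}-3-[2-hydroxy-5-(3-methylbut-2-en-1-yl)-4-(tetrahydro-2H-pyran-2-yloxy)phenyl]propane-1,3-dione (racemic, not isolated) | CC(C)=CCc1cc(C(=O)CC(=O)c2ccc(O)c(/C=C\C(C)=C)c2)c(O)cc1OC3CCCCO3 | intermediate
7 | 1-[2-hydroxy-5-(3-methylbut-2-en-1-yl)-4-(tetrahydro-2H-pyran-2-yloxy)phenyl]-3-[(3Z)-3-(3-methylbut-2-en-1-ylidene)-4-oxocyclohexa-1,5-dien-1-yl]propane-1,3-dione (o-quinone methide, racemic, not isolated) | CC(C)=CCc1cc(C(=O)CC(=O)C2=C/C(=C/C=C(C)C)C(=O)C=C2)c(O)cc1OC3CCCCO3 | intermediate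
8 | 1-(2,2-dimethyl-2H-chromen-6-yl)-3-[2-hydroxy-5-(3-methylbut-2-en-1-yl)-4-(tetrahydro-2H-pyran-2-yloxy)phenyl]propane-1,3-dione (racemic, not isolated) | CC(C)=CCc1cc(C(=O)CC(=O)c2ccc3c(c2)C=CC(C)(C)O3)c(O)cc1OC4CCCCO4 | intermediate
9 | 1-[2,4-dihydroxy-5-(3-methylbut-2-en-1-yl)phenyl]-3-(2,2-dimethyl-2H-chromen-6-yl)propane-1,3-dione (not isolated) | CC(C)=CCc1cc(C(=O)CC(=O)c2ccc3c(c2)C=CC(C)(C)O3)c(O)cc1O | intermediate
10 | Kanzonol E, 2-(2,2-dimethyl-2H-chromen-6-yl)-7-hydroxy-6-(3-methylbut-2-en-1-yl)-4H-chromen-4-one | CC(C)=CCc1cc2c(=O)cc(-c3ccc4c(c3)C=CC(C)(C)O4)oc2cc1O | target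

Total step count: 4. Longest linear sequence: 4 steps (1 → 2 → 3 → 5 → 10).

**Steps most likely to fail**

**Step 4 (bears the label).**
- What may go wrong: slow addition of the excess Grignard reagent to the magnesium diketonate; sequestration of nickel by the chelating diketonate or by the diene product; Z-to-E isomerisation of the dienyl phenoxide before the pericyclic closure.
- Fallback (known chemistry, sets out from 4, returns at 8): the ring expansion is moved onto the small ester, so that no Grignard reagent meets the diketone.
- Ester 4 undergoes the known nickel/NHC-catalysed boron insertion into the benzofuran C2–O bond (B2pin2, Cs2CO3). After hydrolytic work-up this should give methyl 2-hydroxy-2H-1,2-benzoxaborinine-6-carboxylate F1.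
- Suzuki–Miyaura coupling of this cyclic (Z)-alkenylboron compound with 2-bromopropene should give methyl 4-hydroxy-3-[(1Z)-3-methylbuta-1,3-dien-1-yl]benzoate F2.
- Heating F2 in toluene should lead, through methyl (3Z)-3-(3-methylbut-2-en-1-ylidene)-4-oxocyclohexa-1,5-diene-1-carboxylate F3, to methyl 2,2-dimethyl-2H-chromene-6-carboxylate F4.
- Claisen condensation of F4 with 3 under the conditions of step 3 gives 8, now isolated. Stage (ii) of step 4 then takes 8 through 9 to 10.

**Step 2.**
- What may go wrong: allyl transposition in the transmetalation/reductive elimination, which attaches the branched end of the C5 unit; sluggish oxidative addition into the electron-rich bromide, leading to protodeboronation of the reagent.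
- Fallback (sets out from 2, returns at 3): the C5 chain is built in two stages.
- Coupling of 2 with allylboronic acid pinacol ester, whose allyl group has two identical ends, should give 1-[2-hydroxy-5-(prop-2-en-1-yl)-4-(tetrahydro-2H-pyran-2-yloxy)phenyl]ethan-1-one F5.
- Olefin cross-metathesis of F5 with 2-methylbut-2-ene (second-generation Ru carbene catalyst, CH2Cl2, 40 °C) should convert the allyl group into the prenyl group of 3.

**Step 3.**
- What may go wrong: incomplete intermolecular C-acylation; acyl transfer to the phenoxide oxygen; retro-Claisen cleavage on prolonged heating.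
- Fallback (sets out from 3, returns at 5): the C–C bond is made intramolecularly.
- O-Acylation of 3 with commercial 1-benzofuran-5-carbonyl chloride in pyridine should give 2-acetyl-4-(3-methylbut-2-en-1-yl)-5-(tetrahydro-2H-pyran-2-yloxy)phenyl 1-benzofuran-5-carboxylate F6.
- Baker–Venkataraman rearrangement of F6 (KOH, pyridine, 50 °C) should deliver 5.

**Further compounds**
F1 | step 4 | methyl 2-hydroxy-2H-1,2-benzoxaborinine-6-carboxylate | COC(=O)c1ccc2OB(O)C=Cc2c1
F2 | step 4 | methyl 4-hydroxy-3-[(1Z)-3-methylbuta-1,3-dien-1-yl]benzoate | COC(=O)c1ccc(O)c(/C=C\C(C)=C)c1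
F3 | step 4 | methyl (3Z)-3-(3-methylbut-2-en-1-ylidene)-4-oxocyclohexa-1,5-diene-1-carboxylate | COC(=O)C1=C/C(=C/C=C(C)C)C(=O)C=C1
F4 | step 4 | methyl 2,2-dimethyl-2H-chromene-6-carboxylate | COC(=O)c1ccc2c(c1)C=CC(C)(C)O2
F5 | step 2 | 1-[2-hydroxy-5-(prop-2-en-1-yl)-4-(tetrahydro-2H-pyran-2-yloxy)phenyl]ethan-1-one (racemic) | CC(=O)c1cc(CC=C)c(OC2CCCCO2)cc1O
F6 | step 3 | 2-acetyl-4-(3-methylbut-2-en-1-yl)-5-(tetrahydro-2H-pyran-2-yloxy)phenyl 1-benzofuran-5-carboxylate (racemic) | CC(=O)c1cc(CC=C(C)C)c(OC2CCCCO2)cc1OC(=O)c3ccc4occc4c3
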